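**Retrosynthetic overview**

1. Ring letters: A = the two guaiacyl rings of the C6C3 units, B = aryl of the lactone β-benzyl (open 7S,8S diol unit), C = aryl of the α-benzyl (2R,3S phenylcoumaran). Both C6C3 units are the same (7S,8S) anti-1,3-diol; the coumaran comes from it by SN1 O–C7 closure.
2. Both units ⇐ one twofold isothiourea-catalysed aldol-lactonisation of a bis(arylacetic acid) with O-benzylvanillin (both C7–C8 bonds, four stereocentres), the β-lactones being opened in the same flask by NaBH4.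
3. Bis(arylacetic acid) ⇐ twofold Negishi–Reformatsky arylation of a dibromo trans-dibenzylbutyrolactone ⇐ trans-selective enolate benzylation.
4. (S)-β-Benzyl-γ-butyrolactone ⇐ D-proline cross-aldol of O-benzyl-5-bromovanillin with methyl 4-oxobutanoate (first stereocentre), reduction–lactonisation, deoxygenation.
5. Ring order: γ-lactone → two transient β-lactones → transient 1,3-dioxane on the ring B unit → dihydrofuran of the coumaran.

Assumption: the facial senses of D-proline, (2R,3S)-HyperBTM and the fallback thiazolidinethione auxiliary follow their accepted transition-state models; should one prove opposite, its mirror image is used.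

**Route**

Step 1
Reactants: 1 5-bromovanillin (3-bromo-4-hydroxy-5-methoxybenzaldehyde)
Product: 2 4-(benzyloxy)-3-bromo-5-methoxybenzaldehyde
Conditions: BnBr, K2CO3, DMF, 60 °C
Reagents that add atoms: benzyl bromide, BrCc1ccccc1
Why: Williamson ether synthesis on an acidic phenol; the benzyl ether masks the ring B phenol until the final hydrogenolysis.

Step 2
Reactants: 2 4-(benzyloxy)-3-bromo-5-methoxybenzaldehyde; 3 methyl 4-oxobutanoate (2.5 equiv)
Product: 5 (S)-4-[(S)-[4-(benzyloxy)-3-bromo-5-methoxyphenyl](hydroxy)methyl]dihydrofuran-2(3H)-one, via anti-aldol aldehyde 4 (not isolated)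
Conditions: D-proline (30 mol %), DMF, 4 °C, 48 h; then MeOH, NaBH4, −20 → 0 °C; 1 M HCl work-up
Reagents that add atoms: none
Why: Proline-catalysed enamine cross-aldol through the carboxylic-acid-directed chair transition state gives the anti adduct with the future lactone β-carbon R (first stereocentre, from achiral materials), and NaBH4 reduction of the formyl group triggers lactonisation onto the methyl ester.

Step 3
Reactants: 5 hydroxy lactone
Product: 6 (S)-4-[4-(benzyloxy)-3-bromo-5-methoxybenzyl]dihydrofuran-2(3H)-one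
Conditions: Et3SiH (3 equiv), CF3CO2H (10 equiv), CH2Cl2, 0 °C → rt
Reagents that add atoms: none
Why: Ionic hydrogenation (benzylic cation trapped by silane hydride) removes the carbinol stereocentre that is not needed and leaves the lactone centre, the aryl bromide and the benzyl ether untouched.

Step 4
Reactants: 1 5-bromovanillin
Product: 7 3-bromo-5-methoxy-4-(triisopropylsilyloxy)benzaldehyde
Conditions: iPr3SiCl, imidazole, DMF, rt
Reagents that add atoms: chlorotriisopropylsilane, CC(C)[Si](Cl)(C(C)C)C(C)C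
Why: Phenol silylation; the fluoride-labile silyl ether is orthogonal to benzyl, so only the ring C phenol can later be freed for ring closure.

Step 5
Reactants: 7 silyl-protected aldehyde
Product: 8 [3-bromo-5-methoxy-4-(triisopropylsilyloxy)phenyl]methanol
Conditions: NaBH4, THF/EtOH, 0 °C
Reagents that add atoms: none
Why: Borohydride reduction of an aryl aldehyde; the hindered aryl silyl ether survives.

Step 6
Reactants: 8 benzylic alcohol
Product: 9 3-bromo-5-methoxy-4-(triisopropylsilyloxy)benzyl bromide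
Conditions: CBr4, PPh3, CH2Cl2, 0 °C (used at once)
Reagents that add atoms: tetrabromomethane, BrC(Br)(Br)Br
Why: Appel reaction under neutral conditions, so no HBr reaches the silyl ether.

Step 7
Reactants: 6 (S)-β-benzyl lactone; 9 benzyl bromide
Product: 11 (3S,4S)-4-[4-(benzyloxy)-3-bromo-5-methoxybenzyl]-3-[3-bromo-5-methoxy-4-(triisopropylsilyloxy)benzyl]dihydrofuran-2(3H)-one, via lithium enolate 10 (not isolated)
Conditions: LiN(SiMe3)2 (1.05 equiv), THF, −78 °C; then 9, DMPU, −78 → −40 °C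
Reagents that add atoms: none
Why: Lithium enolate alkylation (SN2) occurs anti to the C4 benzyl group, so the new α-centre is set by substrate control as trans-(3S,4S), as in classical dibenzylbutyrolactone lignan syntheses.

Step 8
Reactants: 11 dibromo lactone; 12 (2-tert-butoxy-2-oxoethyl)zinc chloride, ClZnCH2CO2tBu (3 equiv)
Product: 13 (3S,4S)-bis(tert-butyl arylacetate) (11 in which each aryl Br is replaced by CH2CO2tBu)
Conditions: Pd2(dba)3 (2.5 mol %), XPhos (10 mol %), THF, 60 °C
Reagents that add atoms: none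
Why: Twofold Negishi-type coupling of a Reformatsky zinc enolate (oxidative addition of zerovalent palladium into each Ar–Br, transmetalation, reductive elimination); the zinc enolate is too weakly basic to touch the lactone or its α-centre.

Step 9
Reactants: 13 bis(tert-butyl ester)
Product: 14 (3S,4S)-bis(arylacetic acid) (13 with both esters as CO2H)
Conditions: CF3CO2H/CH2Cl2 (1:3), 0 °C → rt
Reagents that add atoms: none
Why: Acidolysis of tert-butyl esters (E1 loss of isobutene); the aryl silyl ether stays on, which prevents the ring C acid from lactonising to a benzofuranone.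

Step 10
Reactants: 14 bis(arylacetic acid); 15 4-(benzyloxy)-3-methoxybenzaldehyde (O-benzylvanillin, 3 equiv)
Product: 18 bis(anti-diol) (each of rings B and C carries a (1S,2S)-1-[4-(benzyloxy)-3-methoxyphenyl]-1,3-dihydroxypropan-2-yl group ortho to its protected phenol), via bis(pivalic mixed anhydride) 16 (not isolated), via bis(β-lactone) 17 (not isolated)
Conditions: tBuCOCl (2.4 equiv), iPr2NEt (2.4 equiv), CH2Cl2, 0 °C; then 15, (2R,3S)-HyperBTM (20 mol %), N,N′-bis[3,5-bis(trifluoromethyl)phenyl]thiourea (20 mol %), iPr2NEt (2.5 equiv), −40 → −10 °C; then EtOH, NaBH4, −20 → 0 °C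
Reagents that add atoms: none
Why: Proposed new method: twofold intermolecular isothiourea-catalysed aldol-lactonisation with a non-activated aromatic aldehyde — each mixed anhydride acylates the isothiourea, iPr2NEt gives the (Z)-C1-ammonium enolate locked by the 1,5-O···S contact, this adds through the face anti to the catalyst phenyl to the thiourea-activated aldehyde, and the aldolate closes on the acyl ammonium (catalyst turnover) to the trans-(3R,4S) β-lactone, so that C8 is set by the catalyst and C7 by the trans-selective asynchronous [2+2] closure; NaBH4 then opens only the strained β-lactones (the γ-lactone is inert at ≤0 °C) to the (7S,8S) anti-diols; closest known reaction types are the isothiourea-catalysed formal [2+2] of arylacetic anhydrides with trifluoromethyl ketones and the intramolecular nucleophile-catalysed aldol-lactonisation.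

Step 11
Reactants: 18 bis(anti-diol) silyl ether
Product: 19 bis(anti-diol) with free ring C phenol
Conditions: Bu4NF (1.2 equiv), AcOH (1.2 equiv), THF, 0 °C
Reagents that add atoms: none
Why: Fluoride-mediated Si–O cleavage buffered by AcOH frees only the ring C phenol; benzyl ethers, diols and the lactone are inert.

Step 12
Reactants: 19 phenol tetraol
Product: 21 tri-O-benzyl target (ring C closed to the trans-(2R,3S) coumaran; ring B unit as free (7S,8S) diol), via coumaran acetonide 20 (not isolated)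
Conditions: 2-methoxypropene (5 equiv), TsOH·H2O (20 mol %), 4 Å MS, CH2Cl2, 0 °C → rt; then NaOAc, AcOH/H2O (4:1), 40 °C
Reagents that add atoms: none
Why: Ketalisation of both diols precedes acid-promoted SN1 closure: the ring C phenol captures the para-benzyloxybenzylic C7 cation to give the trans-(2R,3S) phenylcoumaran (C8 controls the re-formed C7), while on ring B the same cation can only fall back into the trans-diequatorial 4,5-diaryl-1,3-dioxane, which preserves (7S,8S); buffered aqueous acetic acid then hydrolyses the ketals without benzylic ionisation.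

Step 13
Reactants: 21 tri-O-benzyl target
Product: 22 CNP0199264.1 (target)
Conditions: H2 (1 atm), Pd/C (10 wt % palladium on carbon), EtOAc/MeOH, rt
Reagents that add atoms: none
Why: Hydrogenolysis of the three aryl benzyl ethers under neutral conditions, where the benzylic C7–OH and the coumaran C2–O bond are cleaved far more slowly, so no stereocentre is touched.

**Compound list**

1 | 5-bromovanillin | O=Cc1cc(Br)c(O)c(OC)c1 | starting material
2 | 4-(benzyloxy)-3-bromo-5-methoxybenzaldehyde | O=Cc1cc(Br)c(OCc2ccccc2)c(OC)c1 | intermediate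
3 | methyl 4-oxobutanoate | COC(=O)CCC=O | starting material
4 | methyl (3R,4S)-4-[4-(benzyloxy)-3-bromo-5-methoxyphenyl]-3-formyl-4-hydroxybutanoate | COC(=O)C[C@@H](C=O)[C@H](O)c1cc(Br)c(OCc2ccccc2)c(OC)c1 | intermediate
5 | (S)-4-[(S)-[4-(benzyloxy)-3-bromo-5-methoxyphenyl](hydroxy)methyl]dihydrofuran-2(3H)-one | COc1cc([C@@H](O)[C@@H]2COC(=O)C2)cc(Br)c1OCc1ccccc1 | intermediate
6 | (S)-4-[4-(benzyloxy)-3-bromo-5-methoxybenzyl]dihydrofuran-2(3H)-one | COc1cc(C[C@@H]2COC(=O)C2)cc(Br)c1OCc1ccccc1 | intermediate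
7 | 3-bromo-5-methoxy-4-(triisopropylsilyloxy)benzaldehyde | O=Cc1cc(Br)c(O[Si](C(C)C)(C(C)C)C(C)C)c(OC)c1 | intermediate
8 | [3-bromo-5-methoxy-4-(triisopropylsilyloxy)phenyl]methanol | OCc1cc(Br)c(O[Si](C(C)C)(C(C)C)C(C)C)c(OC)c1 | intermediate
9 | 3-bromo-5-methoxy-4-(triisopropylsilyloxy)benzyl bromide | BrCc1cc(Br)c(O[Si](C(C)C)(C(C)C)C(C)C)c(OC)c1 | intermediate
10 | lithium enolate of 6 | [Li+].COc1cc(C[C@@H]2COC([O-])=C2)cc(Br)c1OCc1ccccc1 | intermediate
11 | (3S,4S)-4-[4-(benzyloxy)-3-bromo-5-methoxybenzyl]-3-[3-bromo-5-methoxy-4-(triisopropylsilyloxy)benzyl]dihydrofuran-2(3H)-one | COc1cc(C[C@@H]2COC(=O)[C@H]2Cc2cc(OC)c(O[Si](C(C)C)(C(C)C)C(C)C)c(Br)c2)cc(Br)c1OCc1ccccc1 | intermediate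
12 | (2-tert-butoxy-2-oxoethyl)zinc chloride | CC(C)(C)OC(=O)C[Zn]Cl | starting material
13 | (3S,4S)-bis(tert-butyl arylacetate), each aryl Br of 11 replaced by CH2CO2tBu | COc1cc(C[C@@H]2COC(=O)[C@H]2Cc2cc(OC)c(O[Si](C(C)C)(C(C)C)C(C)C)c(CC(=O)OC(C)(C)C)c2)cc(CC(=O)OC(C)(C)C)c1OCc1ccccc1 | intermediate
14 | (3S,4S)-bis(arylacetic acid) | COc1cc(C[C@@H]2COC(=O)[C@H]2Cc2cc(OC)c(O[Si](C(C)C)(C(C)C)C(C)C)c(CC(O)=O)c2)cc(CC(O)=O)c1OCc1ccccc1 | intermediate
15 | 4-(benzyloxy)-3-methoxybenzaldehyde | O=Cc1ccc(OCc2ccccc2)c(OC)c1 | starting material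
16 | bis(pivalic mixed anhydride) of 14 | COc1cc(C[C@@H]2COC(=O)[C@H]2Cc2cc(OC)c(O[Si](C(C)C)(C(C)C)C(C)C)c(CC(=O)OC(=O)C(C)(C)C)c2)cc(CC(=O)OC(=O)C(C)(C)C)c1OCc1ccccc1 | intermediate
17 | bis(β-lactone), each arylacetic unit as trans-(3R,4S)-4-[4-(benzyloxy)-3-methoxyphenyl]-2-oxooxetan-3-yl | COc1cc(C[C@@H]2COC(=O)[C@H]2Cc2cc(OC)c(O[Si](C(C)C)(C(C)C)C(C)C)c([C@H]3C(=O)O[C@@H]3c3ccc(OCc4ccccc4)c(OC)c3)c2)cc([C@H]2C(=O)O[C@@H]2c2ccc(OCc3ccccc3)c(OC)c2)c1OCc1ccccc1 | intermediate
18 | bis[(1S,2S)-anti-diol], ring B OBn, ring C OSi(iPr)3, lactone (3S,4S) | COc1cc(C[C@@H]2COC(=O)[C@H]2Cc2cc(OC)c(O[Si](C(C)C)(C(C)C)C(C)C)c([C@@H](CO)[C@H](O)c3ccc(OCc4ccccc4)c(OC)c3)c2)cc([C@@H](CO)[C@H](O)c2ccc(OCc3ccccc3)c(OC)c2)c1OCc1ccccc1 | intermediate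
19 | 18 with free ring C phenol | COc1cc(C[C@@H]2COC(=O)[C@H]2Cc2cc(OC)c(O)c([C@@H](CO)[C@H](O)c3ccc(OCc4ccccc4)c(OC)c3)c2)cc([C@@H](CO)[C@H](O)c2ccc(OCc3ccccc3)c(OC)c2)c1OCc1ccccc1 | intermediate
20 | ring C trans-(2R,3S)-coumaran with 3-CH2O–C(CH3)2OCH3, ring B diol as (4S,5S)-2,2-dimethyl-1,3-dioxane | COc1cc(C[C@@H]2COC(=O)[C@H]2Cc2cc(OC)c3c(c2)[C@@H](COC(C)(C)OC)[C@H](c2ccc(OCc4ccccc4)c(OC)c2)O3)cc([C@H]2COC(C)(C)O[C@@H]2c2ccc(OCc3ccccc3)c(OC)c2)c1OCc1ccccc1 | intermediate
21 | tri-O-benzyl target (benzyl on both ring A phenols and on the ring B phenol) | COc1cc(C[C@@H]2COC(=O)[C@H]2Cc2cc(OC)c3c(c2)[C@@H](CO)[C@H](c2ccc(OCc4ccccc4)c(OC)c2)O3)cc([C@@H](CO)[C@H](O)c2ccc(OCc3ccccc3)c(OC)c2)c1OCc1ccccc1 | intermediate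
22 | CNP0199264.1 | COc1cc([C@@H](O)[C@H](CO)c2cc(C[C@@H]3COC(=O)[C@H]3Cc3cc(OC)c4c(c3)[C@@H](CO)[C@H](c3ccc(O)c(OC)c3)O4)cc(OC)c2O)ccc1O | target

**Step count and risks**

Total step count: 13. Longest linear sequence: 10 steps (1 → 2 → 3 → 7 → 8 → 9 → 10 → 11 → 12 → 13); steps 4–6 are the three-step side branch.

Step 3 (ionic deoxygenation). The benzylic cation is flanked by meta-Br and meta-OMe and its para-benzyloxy group is twisted out of conjugation, so ionisation may stall or the lactone carbonyl may intercept the cation. The fallback replaces cationic by radical C–O cleavage (Barton–McCombie). It sets out from 5: 1,1′-thiocarbonyldiimidazole with DMAP gives the O-benzylic imidazole-1-carbothioate F1, and Bu3SnH/AIBN (toluene, 80 °C, slow addition so that the aryl bromide survives) comes back to the route at 6.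

Step 10 (the proposed new aldol-lactonisation, run twice in one flask). The electron-rich aldehyde may be too weak an electrophile, the trans/cis ratio is unproven, the ortho-substituted aryl groups may slow enolate formation, and the borohydride must spare the γ-lactone. The fallback uses known auxiliary chemistry and avoids the β-lactones. It sets out from 14: coupling of both acids with (R)-4-benzyl-1,3-thiazolidine-2-thione (EDC·HCl, DMAP) gives the bis(N-acylthiazolidinethione) F2. The MgBr2·OEt2-catalysed Evans anti-aldol with 15 (Et3N, Me3SiCl, EtOAc; then mild acidic desilylation) gives the bis(anti-aldol adduct) F3. Reductive removal of the auxiliaries with NaBH4 (THF/H2O, 0 °C) comes back to the route at 18.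

Step 12 (closing ring C while the ring B unit stays open and stereochemically intact). The ring B cation might lose its ketal, be captured by the benzyl ether oxygen, or epimerise at C7. The fallback replaces SN1 closure by an SN2 Mitsunobu etherification that never ionises ring B. It sets out from 18: tBuMe2SiCl (2.2 equiv) and imidazole protect the two primary alcohols as the bis(tert-butyldimethylsilyl ether) F4. KHF2 in MeOH cleaves only the aryl silyl ether to give the phenol F5. PPh3/DIAD (THF, 0 °C) closes the ring C phenol onto C7 with inversion to give the trans-(2R,3S) coumaran bis(silyl ether) F6. Bu4NF/AcOH then comes back to the route at 21.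

**Further compounds**

F1 | step 3 | O-{(S)-[4-(benzyloxy)-3-bromo-5-methoxyphenyl][(S)-5-oxotetrahydrofuran-3-yl]methyl} 1H-imidazole-1-carbothioate | COc1cc([C@@H](OC(=S)n2ccnc2)[C@@H]2COC(=O)C2)cc(Br)c1OCc1ccccc1
F2 | step 10 | bis(N-acylthiazolidinethione): 14 with each CO2H as the amide of (R)-4-benzyl-1,3-thiazolidine-2-thione | COc1cc(C[C@@H]2COC(=O)[C@H]2Cc2cc(OC)c(O[Si](C(C)C)(C(C)C)C(C)C)c(CC(=O)N3C(=S)SC[C@H]3Cc3ccccc3)c2)cc(CC(=O)N2C(=S)SC[C@H]2Cc2ccccc2)c1OCc1ccccc1
F3 | step 10 | bis(anti-aldol adduct): each acyl group of F2 as (2R,3S)-2-aryl-3-[4-(benzyloxy)-3-methoxyphenyl]-3-hydroxypropanoyl | COc1cc(C[C@@H]2COC(=O)[C@H]2Cc2cc(OC)c(O[Si](C(C)C)(C(C)C)C(C)C)c([C@@H](C(=O)N3C(=S)SC[C@H]3Cc3ccccc3)[C@H](O)c3ccc(OCc4ccccc4)c(OC)c3)c2)cc([C@@H](C(=O)N2C(=S)SC[C@H]2Cc2ccccc2)[C@H](O)c2ccc(OCc3ccccc3)c(OC)c2)c1OCc1ccccc1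
F4 | step 12 | 18 with both primary alcohols as tert-butyldimethylsilyl ethers | COc1cc(C[C@@H]2COC(=O)[C@H]2Cc2cc(OC)c(O[Si](C(C)C)(C(C)C)C(C)C)c([C@@H](CO[Si](C)(C)C(C)(C)C)[C@H](O)c3ccc(OCc4ccccc4)c(OC)c3)c2)cc([C@@H](CO[Si](C)(C)C(C)(C)C)[C@H](O)c2ccc(OCc3ccccc3)c(OC)c2)c1OCc1ccccc1
F5 | step 12 | F4 with free ring C phenol | COc1cc(C[C@@H]2COC(=O)[C@H]2Cc2cc(OC)c(O)c([C@@H](CO[Si](C)(C)C(C)(C)C)[C@H](O)c3ccc(OCc4ccccc4)c(OC)c3)c2)cc([C@@H](CO[Si](C)(C)C(C)(C)C)[C@H](O)c2ccc(OCc3ccccc3)c(OC)c2)c1OCc1ccccc1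
F6 | step 12 | 21 with both primary alcohols as tert-butyldimethylsilyl ethers (ring C closed to the (2R,3S) coumaran) | COc1cc(C[C@@H]2COC(=O)[C@H]2Cc2cc(OC)c3c(c2)[C@@H](CO[Si](C)(C)C(C)(C)C)[C@H](c2ccc(OCc4ccccc4)c(OC)c2)O3)cc([C@@H](CO[Si](C)(C)C(C)(C)C)[C@H](O)c2ccc(OCc3ccccc3)c(OC)c2)c1OCc1ccccc1
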